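**Strategy.** Carbocycle numbering: C1 (methacrylate), C2 (lactone oxygen), C3 (lactone junction), C4 (hydroxyl), C5, C6 (quaternary). Everything rests on the C3–C4 bond: the C4 hydroxyl is homoallylic to the exocyclic methylene of the γ-lactone, the signature of a carbonyl allylation. The cyclohexane is therefore closed last by an indium-mediated intramolecular Barbier reaction of a 3-(bromomethyl)butenolide with a C4 aldehyde; one operation forms the ring, sets C3 and C4 and unveils the α-methylene lactone. The open-chain precursor already carries the epoxide and the ester; its stereocentres come from a chirality-transferring tetronate Claisen rearrangement (C5, C6), a lactone-controlled ketone reduction (epoxide carbon) and a Brown anti-diol allylboration (C1, C2).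

Key step: step 15

Assumption: the target is handled as the open-chain hydroxy aldehyde drawn (its C4–O lactol tautomer is not treated as a separate compound), and 3-methyltetronic acid is taken as a purchasable building block.

Remark: labels C1–C6 below are those of the target cyclohexane; "side-chain aldehyde" means the CH2–CHO unit on C5.

**Step 1**
Reactants: 1 (S)-but-3-yn-2-ol; 2 allyl bromide
Product: 3 (2S)-hept-6-en-3-yn-2-ol
Conditions: CuI (cat.), K2CO3, n-Bu4NI (cat.), DMF, rt
Reagents that add atoms: none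
Why: Copper-catalysed allylation of the terminal alkyne (copper acetylide displacing the allylic bromide) should give the skipped enyne without touching the carbinol stereocentre.

**Step 2**
Reactants: 3 (2S)-hept-6-en-3-yn-2-ol
Product: 4 (2S,3Z)-hepta-3,6-dien-2-ol
Conditions: H2 (1 atm), Pd/CaCO3 poisoned with Pb(OAc)2 (Lindlar catalyst), quinoline, hexane/EtOAc, rt
Reagents that add atoms: none
Why: Lindlar semihydrogenation adds hydrogen syn to the alkyne only, giving the Z alkene that the later Claisen step requires; the terminal alkene and the stereocentre are untouched.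

**Step 3**
Reactants: 4 (2S,3Z)-hepta-3,6-dien-2-ol; 5 3-methyltetronic acid
Product: 6 4-{[(2R,3Z)-hepta-3,6-dien-2-yl]oxy}-3-methylfuran-2(5H)-one
Conditions: PPh3, DIAD, THF, 0 °C to rt
Reagents that add atoms: none
Why: Mitsunobu etherification: the acidic tetronic acid is alkylated on its enol oxygen with SN2 inversion, so the (S)-alcohol gives the (R)-allyl tetronate, an allyl vinyl ether with ring-fixed enol-ether geometry.

**Step 4**
Reactants: 6 4-{[(2R,3Z)-hepta-3,6-dien-2-yl]oxy}-3-methylfuran-2(5H)-one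
Product: 7 (3R)-3-[(4R,5E)-hepta-1,5-dien-4-yl]-3-methylfuran-2,4(3H,5H)-dione
Conditions: toluene, 140 °C (sealed tube)
Reagents that add atoms: none
Why: Thermal Claisen rearrangement through a chair transition state with the carbinol methyl equatorial: the ring fixes the C-methyl syn to the ether oxygen and the alkene is Z, so the ether stereocentre is transferred to the new quaternary centre (future C6, R) and the adjacent tertiary centre (future C5), which carries propenyl and allyl groups as masked aldehydes.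

**Step 5**
Reactants: 7 (3R)-3-[(4R,5E)-hepta-1,5-dien-4-yl]-3-methylfuran-2,4(3H,5H)-dione
Product: 9 (3R)-3-methyl-3-[(2S)-1,1,4,4-tetramethoxybutan-2-yl]furan-2,4(3H,5H)-dione, via dialdehyde 8 (not isolated)
Conditions: O3, CH2Cl2/MeOH, −78 °C; Me2S; then HC(OMe)3, TsOH·H2O (cat.), MeOH, rt
Reagents that add atoms: ozone, [O-][O+]=O (aldehyde oxygens of 8); trimethyl orthoformate, COC(OC)OC (methoxy groups of 9)
Why: Ozonolysis with reductive work-up cleaves both isolated alkenes (propenyl to the future C4 aldehyde, allyl to the side-chain aldehyde) and acid-catalysed acetalisation masks both at once; no stereocentre is formed and the C5 descriptor changes from R to S by priority only.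

**Step 6**
Reactants: 9 (3R)-3-methyl-3-[(2S)-1,1,4,4-tetramethoxybutan-2-yl]furan-2,4(3H,5H)-dione
Product: 10 (3R,4S)-4-hydroxy-3-methyl-3-[(2S)-1,1,4,4-tetramethoxybutan-2-yl]oxolan-2-one
Conditions: NaBH4, MeOH, −40 °C
Reagents that add atoms: none
Why: Chemoselective borohydride reduction of the ring ketone beside the lactone: hydride should add to the ring face carrying the small methyl group, anti to the branched side chain, giving the (4S)-alcohol that becomes the epoxide carbon.

**Step 7**
Reactants: 10 (3R,4S)-4-hydroxy-3-methyl-3-[(2S)-1,1,4,4-tetramethoxybutan-2-yl]oxolan-2-one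
Product: 11 (2R,3S)-2-[(1S)-1,2-dihydroxyethyl]-3-(2,2-dimethoxyethyl)-N,4,4-trimethoxy-N,2-dimethylbutanamide
Conditions: MeNHOMe·HCl, i-PrMgCl, THF, −20 °C to rt
Reagents that add atoms: N,O-dimethylhydroxylamine hydrochloride, CNOC.Cl
Why: Weinreb aminolysis of the γ-lactone by the magnesium amide opens the ring and frees the primary alcohol, so that the oxygen already on the stereocentre can become the epoxide oxygen; no stereocentre is touched.

**Step 8**
Reactants: 11 (2R,3S)-2-[(1S)-1,2-dihydroxyethyl]-3-(2,2-dimethoxyethyl)-N,4,4-trimethoxy-N,2-dimethylbutanamide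
Product: 13 (2R,3S)-3-(2,2-dimethoxyethyl)-N,4,4-trimethoxy-N,2-dimethyl-2-[(2S)-oxiran-2-yl]butanamide, via tosylate 12 (not isolated)
Conditions: TsCl, Et3N, Bu2SnO (cat.), CH2Cl2, 0 °C; then K2CO3, MeOH, 0 °C
Reagents that add atoms: 4-methylbenzenesulfonyl chloride, Cc1ccc(cc1)S(Cl)(=O)=O (tosyl group of 12 only; 13 gains no atoms)
Why: Tin-catalysed selective sulfonylation of the primary hydroxyl of the 1,2-diol, then intramolecular Williamson etherification (3-exo-tet) by the secondary alkoxide, closes the epoxide with retention at the carbinol carbon, giving the (S)-epoxide carbon of the target.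

**Step 9**
Reactants: 13 (2R,3S)-3-(2,2-dimethoxyethyl)-N,4,4-trimethoxy-N,2-dimethyl-2-[(2S)-oxiran-2-yl]butanamide
Product: 14 (2R,3S)-3-(2,2-dimethoxyethyl)-4,4-dimethoxy-2-methyl-2-[(2S)-oxiran-2-yl]butanal
Conditions: i-Bu2AlH, THF, −78 °C; aq. sodium potassium tartrate
Reagents that add atoms: none
Why: Hydride reduction of the Weinreb amide stops at the aldehyde through the chelated tetrahedral aluminium intermediate; the α-quaternary aldehyde cannot epimerise and epoxide and acetals are inert at −78 °C.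

**Step 10**
Reactants: 14 (2R,3S)-3-(2,2-dimethoxyethyl)-4,4-dimethoxy-2-methyl-2-[(2S)-oxiran-2-yl]butanal; 15 allenylboronic acid pinacol ester
Product: 17 (3R,4S,5S,6S)-6-(2,2-dimethoxyethyl)-7,7-dimethoxy-5-methyl-5-[(2S)-oxiran-2-yl]hept-1-ene-3,4-diol, via borinate 16 (not isolated)
Conditions: (+)-Ipc2BH [from (−)-α-pinene], Et2O, 0 °C; then 14, −78 °C; then H2O2, aq. NaOH, 0 °C to rt
Reagents that add atoms: hydrogen peroxide, OO (hydroxyl oxygen at C2 of 17); (+)-diisopinocampheylborane, [H]B([C@H]1C[C@H]2C[C@@H]([C@@H]1C)C2(C)C)[C@H]1C[C@H]2C[C@@H]([C@@H]1C)C2(C)C (boron and isopinocampheyl groups of 16 only)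
Why: Brown allylboration with the (E)-γ-borylallyl-diisopinocampheylborane made in situ: the closed chair transition state gives the anti relationship, the isopinocampheyl groups are expected (by analogy with allyl- and crotyl-diisopinocampheylboranes) to direct attack to the Re face of the aldehyde (C1, S) against the substrate's Felkin bias, and oxidation of the C–B bond with retention gives C2 (R); the C6 descriptor reads S here by priority only.

**Step 11**
Reactants: 17 (3R,4S,5S,6S)-6-(2,2-dimethoxyethyl)-7,7-dimethoxy-5-methyl-5-[(2S)-oxiran-2-yl]hept-1-ene-3,4-diol; 18 2-(bromomethyl)acrylic acid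
Product: 19 (3R,4S,5S,6S)-6-(2,2-dimethoxyethyl)-4-hydroxy-7,7-dimethoxy-5-methyl-5-[(2S)-oxiran-2-yl]hept-1-en-3-yl 2-(bromomethyl)prop-2-enoate
Conditions: DIC, DMAP (cat.), CH2Cl2, −20 °C
Reagents that add atoms: none
Why: Carbodiimide (Steglich-type) esterification should acylate the less hindered allylic C2 hydroxyl in preference to the C1 hydroxyl flanked by the quaternary centre; low temperature and catalytic DMAP limit attack on the allylic bromide.

**Step 12**
Reactants: 19 (3R,4S,5S,6S)-6-(2,2-dimethoxyethyl)-4-hydroxy-7,7-dimethoxy-5-methyl-5-[(2S)-oxiran-2-yl]hept-1-en-3-yl 2-(bromomethyl)prop-2-enoate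
Product: 20 (5R)-3-(bromomethyl)-5-{(1S,2S,3S)-3-(2,2-dimethoxyethyl)-1-hydroxy-4,4-dimethoxy-2-methyl-2-[(2S)-oxiran-2-yl]butyl}furan-2(5H)-one
Conditions: RuCl2(=CHPh)(PCy3)(H2IMes) (second-generation Grubbs catalyst, 5 mol%), CH2Cl2, 40 °C, 0.005 M
Reagents that add atoms: none
Why: Ring-closing metathesis between the vinyl group on C2 and the acrylate releases ethene and closes the 3-(bromomethyl)butenolide; no other alkene is present, and epoxide, acetals and the free hydroxyl are tolerated.

**Step 13**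
Reactants: 20 (5R)-3-(bromomethyl)-5-{(1S,2S,3S)-3-(2,2-dimethoxyethyl)-1-hydroxy-4,4-dimethoxy-2-methyl-2-[(2S)-oxiran-2-yl]butyl}furan-2(5H)-one; 21 methacrylic anhydride
Product: 22 (1S,2R,3S)-1-[(2R)-4-(bromomethyl)-5-oxo-2,5-dihydrofuran-2-yl]-3-(2,2-dimethoxyethyl)-4,4-dimethoxy-2-methyl-2-[(2S)-oxiran-2-yl]butyl 2-methylprop-2-enoate
Conditions: i-Pr2NEt, DMAP (cat.), CH2Cl2, 0 °C
Reagents that add atoms: none
Why: DMAP-catalysed acylation of the only free hydroxyl (C1) with the anhydride installs the methacrylate with retention; a hindered amine and low temperature are chosen so that the allylic bromide is not alkylated.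

**Step 14**
Reactants: 22 (1S,2R,3S)-1-[(2R)-4-(bromomethyl)-5-oxo-2,5-dihydrofuran-2-yl]-3-(2,2-dimethoxyethyl)-4,4-dimethoxy-2-methyl-2-[(2S)-oxiran-2-yl]butyl 2-methylprop-2-enoate
Product: 23 (1S,2R,3S)-1-[(2R)-4-(bromomethyl)-5-oxo-2,5-dihydrofuran-2-yl]-3-formyl-2-methyl-2-[(2S)-oxiran-2-yl]-5-oxopentyl 2-methylprop-2-enoate
Conditions: PPTS, acetone/H2O (10:1), 35 °C
Reagents that add atoms: water, O
Why: Mild acid-catalysed hydrolysis of the two dimethyl acetals, expected to be much faster than opening of the epoxide on the quaternary carbon, unmasks the C4 and side-chain aldehydes; the dialdehyde is used at once to avoid epimerisation at C5.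

**Step 15**
Reactants: 23 (1S,2R,3S)-1-[(2R)-4-(bromomethyl)-5-oxo-2,5-dihydrofuran-2-yl]-3-formyl-2-methyl-2-[(2S)-oxiran-2-yl]-5-oxopentyl 2-methylprop-2-enoate
Product: 25 (3aR,4S,5S,6R,7S,7aR)-4-hydroxy-6-methyl-3-methylidene-2-oxo-6-[(2S)-oxiran-2-yl]-5-(2-oxoethyl)octahydro-1-benzofuran-7-yl 2-methylprop-2-enoate, via allylindium 24 (not isolated)
Conditions: In powder, THF/H2O (1:1), rt, 0.005 M
Reagents that add atoms: indium, [In] (metal of 24 only; 25 gains no atoms)
Why: Zerovalent indium inserts into the allylic C–Br bond and the allylindium 24 adds through its γ-carbon (C3, the β-carbon of the butenolide) to the C4 aldehyde, the double bond moving into the exocyclic position (Barbier-type SE2′ carbonyl allylation). The closest known reactions are the indium-mediated allylation of aldehydes with 3-(bromomethyl)furan-2(5H)-ones and intramolecular Barbier cyclisations of 2-(bromomethyl)acrylates. The cyclohexane closes in a 6-exo-trig mode on the aldehyde carbonyl through a bicyclic chair–chair (Zimmerman–Traxler) transition state. C3 is set by the tether, because C4 can reach only the butenolide face that carries C1, which enforces the cis ring fusion; C4 is set by the chair, in which the ring-locked (E)-allyl unit and the equatorial aldehyde substituent place the new hydroxyl trans to the lactone carbon on C3. The step needs site selectivity for the C4 aldehyde over the side-chain aldehyde (six- against seven-membered closure, secured by ring size and high dilution) and γ- over α-attack (α-attack would need an eight-membered ring). Esters and the epoxide are inert to allylindium species in aqueous THF.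

**Step 16**
Reactants: 25 (3aR,4S,5S,6R,7S,7aR)-4-hydroxy-6-methyl-3-methylidene-2-oxo-6-[(2S)-oxiran-2-yl]-5-(2-oxoethyl)octahydro-1-benzofuran-7-yl 2-methylprop-2-enoate; 26 formaldehyde
Product: 27 (3aR,4S,5R,6R,7S,7aR)-4-hydroxy-6-methyl-3-methylidene-2-oxo-6-[(2S)-oxiran-2-yl]-5-(3-oxoprop-1-en-2-yl)octahydro-1-benzofuran-7-yl 2-methylprop-2-enoate (CNP0124638.3)
Conditions: pyrrolidine (10 mol%), propionic acid (10 mol%), i-PrOH/H2O, 45 °C
Reagents that add atoms: none
Why: Amine-catalysed Mannich condensation of the side-chain aldehyde with formaldehyde followed by elimination of the amine (organocatalytic α-methylenation) converts CH2–CHO into the 2-substituted acrolein; no stereocentre is involved, the C5 descriptor becoming R by priority only.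

**Compound list**

1 | (S)-but-3-yn-2-ol | C[C@H](O)C#C | starting material
2 | allyl bromide | C=CCBr | starting material
3 | (2S)-hept-6-en-3-yn-2-ol | C[C@H](O)C#CCC=C | intermediate
4 | (2S,3Z)-hepta-3,6-dien-2-ol | C[C@H](O)/C=C\CC=C | intermediate
5 | 3-methyltetronic acid (4-hydroxy-3-methylfuran-2(5H)-one) | CC1=C(O)COC1=O | starting material
6 | 4-{[(2R,3Z)-hepta-3,6-dien-2-yl]oxy}-3-methylfuran-2(5H)-one | CC1=C(O[C@H](C)/C=C\CC=C)COC1=O | intermediate
7 | (3R)-3-[(4R,5E)-hepta-1,5-dien-4-yl]-3-methylfuran-2,4(3H,5H)-dione | C/C=C/[C@@H](CC=C)[C@]1(C)C(=O)COC1=O | intermediate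
8 | (2S)-2-[(3R)-3-methyl-2,4-dioxooxolan-3-yl]butanedial | O=CC[C@H](C=O)[C@]1(C)C(=O)COC1=O | intermediate (not isolated)
9 | (3R)-3-methyl-3-[(2S)-1,1,4,4-tetramethoxybutan-2-yl]furan-2,4(3H,5H)-dione | COC(OC)C[C@H](C(OC)OC)[C@]1(C)C(=O)COC1=O | intermediate
10 | (3R,4S)-4-hydroxy-3-methyl-3-[(2S)-1,1,4,4-tetramethoxybutan-2-yl]oxolan-2-one | COC(OC)C[C@H](C(OC)OC)[C@]1(C)[C@H](O)COC1=O | intermediate
11 | (2R,3S)-2-[(1S)-1,2-dihydroxyethyl]-3-(2,2-dimethoxyethyl)-N,4,4-trimethoxy-N,2-dimethylbutanamide | CON(C)C(=O)[C@@](C)([C@H](O)CO)[C@H](CC(OC)OC)C(OC)OC | intermediate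
12 | (2S)-2-{(2R,3S)-3-(2,2-dimethoxyethyl)-4,4-dimethoxy-1-[methoxy(methyl)amino]-2-methyl-1-oxobutan-2-yl}-2-hydroxyethyl 4-methylbenzenesulfonate | CON(C)C(=O)[C@@](C)([C@H](O)COS(=O)(=O)c1ccc(C)cc1)[C@H](CC(OC)OC)C(OC)OC | intermediate (not isolated)
13 | (2R,3S)-3-(2,2-dimethoxyethyl)-N,4,4-trimethoxy-N,2-dimethyl-2-[(2S)-oxiran-2-yl]butanamide | CON(C)C(=O)[C@@](C)([C@H]1CO1)[C@H](CC(OC)OC)C(OC)OC | intermediate
14 | (2R,3S)-3-(2,2-dimethoxyethyl)-4,4-dimethoxy-2-methyl-2-[(2S)-oxiran-2-yl]butanal | O=C[C@@](C)([C@H]1CO1)[C@H](CC(OC)OC)C(OC)OC | intermediate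
15 | allenylboronic acid pinacol ester (4,4,5,5-tetramethyl-2-(propa-1,2-dien-1-yl)-1,3,2-dioxaborolane) | C=C=CB1OC(C)(C)C(C)(C)O1 | starting material
16 | diisopinocampheylborinate of the C1 alkoxide bearing the pinacol boronate at C2 (adduct of 14 with the in-situ allylborane) | C=C[C@@H](B1OC(C)(C)C(C)(C)O1)[C@@H](OB([C@H]1C[C@H]2C[C@@H]([C@@H]1C)C2(C)C)[C@H]1C[C@H]2C[C@@H]([C@@H]1C)C2(C)C)[C@@](C)([C@H]1CO1)[C@H](CC(OC)OC)C(OC)OC | intermediate (not isolated)
17 | (3R,4S,5S,6S)-6-(2,2-dimethoxyethyl)-7,7-dimethoxy-5-methyl-5-[(2S)-oxiran-2-yl]hept-1-ene-3,4-diol | C=C[C@@H](O)[C@@H](O)[C@@](C)([C@H]1CO1)[C@H](CC(OC)OC)C(OC)OC | intermediate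
18 | 2-(bromomethyl)acrylic acid | C=C(CBr)C(=O)O | starting material
19 | (3R,4S,5S,6S)-6-(2,2-dimethoxyethyl)-4-hydroxy-7,7-dimethoxy-5-methyl-5-[(2S)-oxiran-2-yl]hept-1-en-3-yl 2-(bromomethyl)prop-2-enoate | C=C[C@@H](OC(=O)C(=C)CBr)[C@@H](O)[C@@](C)([C@H]1CO1)[C@H](CC(OC)OC)C(OC)OC | intermediate
20 | (5R)-3-(bromomethyl)-5-{(1S,2S,3S)-3-(2,2-dimethoxyethyl)-1-hydroxy-4,4-dimethoxy-2-methyl-2-[(2S)-oxiran-2-yl]butyl}furan-2(5H)-one | O=C1O[C@H](C=C1CBr)[C@@H](O)[C@@](C)([C@H]2CO2)[C@H](CC(OC)OC)C(OC)OC | intermediate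
21 | methacrylic anhydride | CC(=C)C(=O)OC(=O)C(C)=C | starting material
22 | (1S,2R,3S)-1-[(2R)-4-(bromomethyl)-5-oxo-2,5-dihydrofuran-2-yl]-3-(2,2-dimethoxyethyl)-4,4-dimethoxy-2-methyl-2-[(2S)-oxiran-2-yl]butyl 2-methylprop-2-enoate | O=C1O[C@H](C=C1CBr)[C@@H](OC(=O)C(C)=C)[C@@](C)([C@H]2CO2)[C@H](CC(OC)OC)C(OC)OC | intermediate
23 | (1S,2R,3S)-1-[(2R)-4-(bromomethyl)-5-oxo-2,5-dihydrofuran-2-yl]-3-formyl-2-methyl-2-[(2S)-oxiran-2-yl]-5-oxopentyl 2-methylprop-2-enoate | O=C1O[C@H](C=C1CBr)[C@@H](OC(=O)C(C)=C)[C@@](C)([C@H]2CO2)[C@H](CC=O)C=O | intermediate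
24 | allylindium derived from 23, drawn as the dibromoindium (trivalent indium) species | O=C1O[C@H](C=C1C[In](Br)Br)[C@@H](OC(=O)C(C)=C)[C@@](C)([C@H]2CO2)[C@H](CC=O)C=O | intermediate (not isolated)
25 | (3aR,4S,5S,6R,7S,7aR)-4-hydroxy-6-methyl-3-methylidene-2-oxo-6-[(2S)-oxiran-2-yl]-5-(2-oxoethyl)octahydro-1-benzofuran-7-yl 2-methylprop-2-enoate | C=C(C)C(=O)O[C@@H]1[C@@H]2OC(=O)C(=C)[C@@H]2[C@@H](O)[C@@H](CC=O)[C@]1(C)[C@H]1CO1 | intermediate
26 | formaldehyde | C=O | starting material
27 | (3aR,4S,5R,6R,7S,7aR)-4-hydroxy-6-methyl-3-methylidene-2-oxo-6-[(2S)-oxiran-2-yl]-5-(3-oxoprop-1-en-2-yl)octahydro-1-benzofuran-7-yl 2-methylprop-2-enoate (CNP0124638.3) | C=C(C)C(=O)O[C@@H]1[C@@H]2OC(=O)C(=C)[C@@H]2[C@@H](O)[C@@H](C(=C)C=O)[C@]1(C)[C@H]1CO1 | target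

**Step count.** Total steps: 16. Longest linear sequence: 16 (1 → 27).

**Steps most likely to fail**

1. Step 15 (key step). The risk is loss of site selectivity, with the allylindium attacking the unhindered side-chain aldehyde in a seven-membered closure, or epimerisation at C5 of the free dialdehyde before cyclisation. The fallback replaces the Barbier reaction by an intramolecular allylboration whose nucleophile is installed before the aldehydes are unmasked. Setting out from 22, palladium-catalysed borylation of the allylic bromide (bis(pinacolato)diboron, Pd(dba)2 cat., toluene, 50 °C) should give the allylboronate F1. Hydrolysis of both acetals under the conditions of step 14 should give the dialdehyde allylboronate F2. On gentle warming this is expected to cyclise without any metal halide through the closed six-membered allylboration transition state to the pinacol borate ester F3. Aqueous NaHCO3 work-up cleaves the B–O bond and the route is rejoined at 25.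

2. Step 10. The risk is poor facial selectivity, because reagent control must override the Felkin-type bias of the α-quaternary aldehyde, together with slow addition to the hindered carbonyl. The fallback is a catalyst-controlled transfer-hydrogenative allylation. Setting out from 14, prop-2-ene-1,1-diyl dibenzoate with [Ir(cod)Cl]2, (R)-SEGPHOS (or its antipode, whichever delivers the 3R,4S adduct), 4-chloro-3-nitrobenzoic acid and K3PO4 in i-PrOH/THF at 90 °C should give the anti diol as the C2 monobenzoate of 17, F4. Methanolysis (K2CO3, MeOH, 0 °C) removes the benzoate and the route is rejoined at 17.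

3. Step 13. The risk is consumption of the acylation catalyst and base by the allylic bromide (N-alkylation) together with sluggish acylation of the hindered C1 hydroxyl. The fallback introduces the bromide only after the methacrylate. Setting out from 17, esterification of the C2 hydroxyl with 2-{[(triethylsilyl)oxy]methyl}acrylic acid (DIC, DMAP) should give the silyloxymethyl acrylate F5. Ring-closing metathesis as in step 12 gives the silyloxymethyl butenolide F6. Methacrylic anhydride, Et3N and DMAP, now with no alkylating group present, give the methacrylate F7. HF·pyridine in THF removes the silyl group to give the allylic alcohol F8. CBr4/PPh3 at −20 °C converts it into the bromide and the route is rejoined at 22.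

**Further compounds**

F1 | step 15 | allylboronate: pinacol boronate analogue of 22 (CH2Br replaced by CH2Bpin) | O=C1O[C@H](C=C1CB2OC(C)(C)C(C)(C)O2)[C@@H](OC(=O)C(C)=C)[C@@](C)([C@H]3CO3)[C@H](CC(OC)OC)C(OC)OC
F2 | step 15 | dialdehyde allylboronate: pinacol boronate analogue of 23 | O=C1O[C@H](C=C1CB2OC(C)(C)C(C)(C)O2)[C@@H](OC(=O)C(C)=C)[C@@](C)([C@H]3CO3)[C@H](CC=O)C=O
F3 | step 15 | pinacol borate ester of the C4 hydroxyl of 25 | C=C(C)C(=O)O[C@@H]1[C@@H]2OC(=O)C(=C)[C@@H]2[C@@H](OB2OC(C)(C)C(C)(C)O2)[C@@H](CC=O)[C@]1(C)[C@H]1CO1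
F4 | step 10 | C2 monobenzoate of 17: (3R,4S,5S,6S)-6-(2,2-dimethoxyethyl)-4-hydroxy-7,7-dimethoxy-5-methyl-5-[(2S)-oxiran-2-yl]hept-1-en-3-yl benzoate | C=C[C@@H](OC(=O)c1ccccc1)[C@@H](O)[C@@](C)([C@H]1CO1)[C@H](CC(OC)OC)C(OC)OC
F5 | step 13 | C2 ester of 17 with 2-{[(triethylsilyl)oxy]methyl}acrylic acid | C=C[C@@H](OC(=O)C(=C)CO[Si](CC)(CC)CC)[C@@H](O)[C@@](C)([C@H]1CO1)[C@H](CC(OC)OC)C(OC)OC
F6 | step 13 | 3-{[(triethylsilyl)oxy]methyl}butenolide analogue of 20 | O=C1O[C@H](C=C1CO[Si](CC)(CC)CC)[C@@H](O)[C@@](C)([C@H]2CO2)[C@H](CC(OC)OC)C(OC)OC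
F7 | step 13 | C1 methacrylate of F6 | O=C1O[C@H](C=C1CO[Si](CC)(CC)CC)[C@@H](OC(=O)C(C)=C)[C@@](C)([C@H]2CO2)[C@H](CC(OC)OC)C(OC)OC
F8 | step 13 | 3-(hydroxymethyl)butenolide analogue of 22 | O=C1O[C@H](C=C1CO)[C@@H](OC(=O)C(C)=C)[C@@](C)([C@H]2CO2)[C@H](CC(OC)OC)C(OC)OC
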